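The violet run, with partner charged at 250% of the substrate, reads 18% target after 60.0 min. If each target takes one partner, as I assume, that is 7.20% of violet's partner charge.

the same everywhere: substrate 0.10 M

|  | partner | remark | time |
|---|---|---|---|
| amber | 0.033 M | run made earlier |  |
| violet | 0.25 M | run made earlier |  |
| south-west | 0.0250 M |  | 80 min |
| east | 0.0500 M |  | 80 min |
| west | 0.100 M |  | 80 min |
| north | 0.200 M |  | 80 min |

| amber: time / min | amber: target / % | violet: time / min | violet: target / % |
|---|---|---|---|
| 3.00 | 0 | 8.00 | 1 |
| 8.00 | 0 | 15.0 | 3 |
| 15.0 | 0 | 25.0 | 5 |
| 25.0 | 1 | 30.0 | 9 |
| 30.0 | 0 | 40.0 | 13 |
| 40.0 | 2 | 50.0 | 13 |
| 60.0 | 5 | 60.0 | 18 |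

(each reading ± 2 percentage points)

- what was read earlier has a scatter of 2 percentage points, one standard deviation
- a reading or a percentage of target counts all its forms, free or not
- "hardly changes" means that all values lie within two and a half points (for a concentration: within two and a half percent of the largest)

- amount of target at the end, in percent of the substrate charged for south-west, east, west, north, in this order
- how the row runs (falls all the way / hardly changes / rises all the way / falls, then rises / rises, then falls)

So I keep the books on the partner. I take each partner to have the same chance per minute whatever the charge, the pseudo-first-order view, so a flask's target is a common share times its partner charge. Amber gives 15.2% for that share, give or take 6.1 percentage points, while violet's margin is 0.8 points, and so I lean on violet. Violet reads twice at 60.0 min what it read at 30.0 min, in twice the time, so I let the share grow in step with time. That gives the spent share, the part of a flask's own partner charge turned into target by the end: 9.60%.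

In south-west the partner is the limiting reagent. Its ledger, in parts of the substrate charged, is:

partner charged: 25.0%

into target: 2.40%

left unspent: 22.6%

The same share gives 4.80% for east, 9.60% for west and 19.2% for north, so my row rises all the way. Amber's share stands higher than violet's, which warns me that the low end may read above this.

The forecast gives 4%, 7.5%, 13% and 22%, above my row at both ends, with the shape rises all the way, and says “More partner should therefore give more target throughout”.

The flask gives 3.77%, 7.17%, 13.0% and 21.6%: rises all the way.

    crystals ⇌ target, rate k1*(cs1 - [target]) while solid is left; crystals form when [target] > cs1 (solubility = 15.0 mM, k = 2.30 /min)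
    substrate → intermediate (k = 0.00950 /min)
    substrate + intermediate → side product (k = 0.00620 /M/min)
    intermediate → decomposed reagent (k = 0.0160 /min)
    partner + intermediate → target (k = 0.110 /M/min)

South-west has spent 15.1% of its partner, above my 9.60%, and that share of its charge of 25.0% closes the books at 3.77% target. North has spent 10.8% of a charge of 200%, which gives 21.6% target, crystals included. At 32.5 min in south-west, intermediate goes to decomposed reagent 6.1 times as fast as it goes to target. At the end south-west holds 23.8% as decomposed reagent against 3.77% as target.

Readings and results are calculated on assumed constants.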